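The earlier runs and the new flask stem from a simulated flask with constants of no real substance; scatter was added.

Slowness comes first: the midnight run shows 0.2% of left-handed product after 1.00 min but 29.3% after 8.00 min.

all flasks: left-handed substrate 0.80 M; right-handed substrate 0.80 M; precatalyst 0.80 mM; added ligand 0.44 mM
- noon: reagent 1 M; run made earlier
- midnight: reagent 2.1 M; run made earlier
- alpha: reagent 0.800 M; time 15 min
- epsilon: reagent 1.50 M; time 15 min

| run | time / min | right-handed substrate / % | left-handed substrate / % | left-handed product / % |
|---|---|---|---|---|
| noon | 0.667 | 49.5 | 50.3 | 0.2 |
| noon | 2.00 | 49.2 | 48.9 | 0.5 |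
| noon | 4.00 | 47.5 | 45.5 | 5.3 |
| noon | 5.00 | 45.2 | 42.6 | 7.8 |
| noon | 8.00 | 39.2 | 32.7 | 17.5 |
| midnight | 0.667 | 49.6 | 49.6 | 0 |
| midnight | 1.00 | 49.5 | 49.3 | 0.2 |
| midnight | 2.00 | 48.9 | 47.6 | 3.0 |
| midnight | 4.00 | 44.3 | 40.1 | 9.4 |
| midnight | 8.00 | 29.9 | 20.0 | 29.3 |

(each reading ± 0.3 percentage points)

- catalyst is single-handed; left-handed substrate and right-handed substrate are mirror images of each other, charged as a racemate, each of them at the stated concentration
- an excess is the difference of the two amounts in percent of their sum
- an excess is below zero if the other one leads

* which of the two ends with the higher excess of right-handed substrate over left-handed substrate among what is left of the two ("neither" if they lie within 2 percentage points) (alpha / epsilon / neither)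
* excess of right-handed substrate over left-handed substrate among what is left of the two at the end, alpha
* excess of right-handed substrate over left-handed substrate among what is left of the two at the end, epsilon

Work with fractions left, not fractions made. Let fL and fS be the fractions of left-handed and right-handed substrate left. Then the selectivity factor s = ln(fL)/ln(fS) reads 1.78 at midnight and 1.75 at noon, on 2.10 times the reagent. The excess is (fS − fL)/(fS + fL).

Counting one reagent per substrate, alpha's reagent covers half of the substrate. It is the limiting reagent there, and on that count the sum of the two fractions left reaches a floor of 1.00 once the reagent is spent. The last midnight reading stands at that floor, 0.400 and 0.598, so its excess, as read, is an upper estimate for alpha: 19.8%.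

For epsilon, take x = ln(1/fL). Doubling the time from 4.00 min to 8.00 min multiplies x by 4.15, and midnight's x is 2.16 times noon's. Scaling x with charge and squared time gives 2.30, and through s an excess of 46.6%. That scaling holds reagent at its charge, so this too is an upper estimate.

Your forecast names epsilon, with 19% for alpha and 38% for epsilon, holding that “selectivity is about 1.8 and independent of reagent”. Both values lie under these upper estimates, so this reckoning keeps them.

Alpha ends at 15.8% and epsilon at 35.0%, so epsilon leads, as forecast.

    precatalyst → catalyst (k = 0.00141 s⁻¹)
    reagent + catalyst + right-handed substrate → catalyst + right-handed product (k = 21.6 L² mol⁻² s⁻¹)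
    catalyst + added ligand ⇌ idle complex, settled at all times (K = 31000 L mol⁻¹)
    reagent + catalyst + left-handed substrate → catalyst + left-handed product (k = 37.0 L² mol⁻² s⁻¹)

Alpha lies 3.2 percentage points under the forecast and still holds 10% of its reagent at 15.0 min. Its 46% of left-handed substrate left gives, through s, 65.0% of right-handed substrate and an excess of 16.7%. A neighbour of alpha is charged with 0.32 M of reagent and keeps 77% of its left-handed substrate. Through s, that gives 86.1% of right-handed substrate and an excess of 5.86%. The neighbour flask gives 5.56%.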